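**Retrosynthetic overview**

1. Feature used (atom labels of the two identical drimane halves, C1–C10, with C11/C12 as the ethano bridge): each quaternary, methyl-bearing C10 lies between sp2 C9 of the tetrasubstituted C8=C9 alkene and C5. Ring B with one extra alkene at C5=C6 is therefore the cyclohexa-1,4-diene left by reductive methylation of an aromatic ring B carrying a carboxamide on C10.
2. Last disconnections: removal of the C1 oxygen and trans hydrogenation of C5=C6; before that, both rings A are opened at C1–C2 (alkyllithium acylation on the C10 carboxamide, whose carbon becomes C1).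
3. Key disconnection: both C10–CH3 bonds, formed in one double Birch reduction–methylation of the bibenzyl bis-benzamide 13 of (R)-2-(methoxymethyl)pyrrolidine.
4. 13 comes from monomer 11 by benzylic lithiation and oxidative C11–C12 coupling. 11 comes from 2,3-dimethylbenzoic acid by ortho-iodination at C5, amidation, and copper-catalysed aryl Grignard addition to diethyl isopropylidenemalonate (C5–C4 bond, quaternary C4), then trimming to the C4–C3–C2–O chain.
5. Ring order: rings B are present from the start as arenes and are dearomatised at step 8; rings A are closed at step 11.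

Key step: step 8

Assumption: the sense of induction at C10 is taken from the chelated lithium enolate model of these amides, by which the (R)-amine should give the configuration drawn; should a single-ring trial show the opposite sense, the (S)-amine is used and nothing else changes.

**Route**

Step 1
Reactants: 1 2,3-dimethylbenzoic acid
Product: 2 6-iodo-2,3-dimethylbenzoic acid
Conditions: Pd(OAc)2 (5 mol%), PhI(OAc)2 (0.75 equiv), I2 (0.75 equiv), DMF, 100 °C
Reagents that add atoms: iodine, II
Why: Carboxylate-directed ortho C–H iodination: the carboxylate guides cyclopalladation to the only free ortho position (the future C5) and acetyl hypoiodite formed from PhI(OAc)2 and I2 iodinates the aryl–palladium bond, so the site of the later side chain is fixed without competition from the benzylic methyl groups.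

Step 2
Reactants: 2 6-iodo-2,3-dimethylbenzoic acid; 3 (R)-2-(methoxymethyl)pyrrolidine
Product: 5 (6-iodo-2,3-dimethylphenyl)[(2R)-2-(methoxymethyl)pyrrolidin-1-yl]methanone, via acid chloride 4 (not isolated)
Conditions: (COCl)2, DMF (cat), CH2Cl2, 0 °C to rt; then 3, Et3N, CH2Cl2, 0 °C to rt
Reagents that add atoms: none
Why: Acid chloride formation followed by N-acylation of the secondary amine (amide coupling), which works even for a di-ortho-substituted benzoyl chloride and leaves the pyrrolidine stereocentre untouched.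

Step 3
Reactants: 5 (6-iodo-2,3-dimethylphenyl)[(2R)-2-(methoxymethyl)pyrrolidin-1-yl]methanone; 6 diethyl isopropylidenemalonate
Product: 8 diethyl 2-[2-(2-{[(2R)-2-(methoxymethyl)pyrrolidin-1-yl]carbonyl}-3,4-dimethylphenyl)propan-2-yl]propanedioate, via arylmagnesium chloride 7 (not isolated)
Conditions: i-PrMgCl·LiCl, THF, −20 °C; then CuI (10 mol%), 6, −20 °C to rt; aq NH4Cl
Reagents that add atoms: none
Why: Iodine–magnesium exchange is fast next to the chelating tertiary amide and spares it, and copper-catalysed conjugate addition of the aryl Grignard reagent to the doubly activated alkylidene malonate (chosen because simple β,β-disubstituted enoates accept aryl copper species poorly) forms the C5–C4 bond and the quaternary C4.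

Step 4
Reactants: 8 diethyl 2-[2-(2-{[(2R)-2-(methoxymethyl)pyrrolidin-1-yl]carbonyl}-3,4-dimethylphenyl)propan-2-yl]propanedioate
Product: 9 ethyl 3-(2-{[(2R)-2-(methoxymethyl)pyrrolidin-1-yl]carbonyl}-3,4-dimethylphenyl)-3-methylbutanoate
Conditions: LiCl, H2O, DMSO, 160 °C
Reagents that add atoms: none
Why: Krapcho dealkoxycarbonylation removes one ester of the malonate with loss of CO2 under neutral conditions that leave the tertiary amide and the remaining ester intact.

Step 5
Reactants: 9 ethyl 3-(2-{[(2R)-2-(methoxymethyl)pyrrolidin-1-yl]carbonyl}-3,4-dimethylphenyl)-3-methylbutanoate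
Product: 10 [6-(4-hydroxy-2-methylbutan-2-yl)-2,3-dimethylphenyl][(2R)-2-(methoxymethyl)pyrrolidin-1-yl]methanone
Conditions: LiBH4, THF, rt to 50 °C
Reagents that add atoms: none
Why: Chemoselective hydride reduction: LiBH4 reduces the ester to the primary alcohol (C2–OH) while the hindered tertiary benzamide is not attacked.

Step 6
Reactants: 10 [6-(4-hydroxy-2-methylbutan-2-yl)-2,3-dimethylphenyl][(2R)-2-(methoxymethyl)pyrrolidin-1-yl]methanone
Product: 11 [6-(4-{[tert-butyl(dimethyl)silyl]oxy}-2-methylbutan-2-yl)-2,3-dimethylphenyl][(2R)-2-(methoxymethyl)pyrrolidin-1-yl]methanone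
Conditions: TBSCl, imidazole, DMF, rt
Reagents that add atoms: tert-butyldimethylsilyl chloride, CC(C)(C)[Si](C)(C)Cl
Why: Standard silylation of the primary alcohol gives a TBS ether that tolerates s-BuLi and lithium in ammonia.

Step 7
Reactants: 11 [6-(4-{[tert-butyl(dimethyl)silyl]oxy}-2-methylbutan-2-yl)-2,3-dimethylphenyl][(2R)-2-(methoxymethyl)pyrrolidin-1-yl]methanone (2 equiv)
Product: 13 1,2-bis[3-(4-{[tert-butyl(dimethyl)silyl]oxy}-2-methylbutan-2-yl)-2-{[(2R)-2-(methoxymethyl)pyrrolidin-1-yl]carbonyl}-6-methylphenyl]ethane, via benzyllithium 12 (not isolated)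
Conditions: s-BuLi, THF, −78 °C; then CuCl2 (anhydrous, 1.1 equiv), −78 °C to rt
Reagents that add atoms: none
Why: Amide-directed lateral lithiation removes a proton from the C11 methyl ortho to the twisted carboxamide (both ring ortho positions are blocked) and oxidation of benzyllithium 12 by divalent copper chloride couples two benzylic carbons to the C11–C12 bond (oxidative homocoupling of an organolithium); the slowly rotating aryl–carbonyl axes only give rotamer mixtures that converge at step 8.

Step 8
Reactants: 13 1,2-bis[3-(4-{[tert-butyl(dimethyl)silyl]oxy}-2-methylbutan-2-yl)-2-{[(2R)-2-(methoxymethyl)pyrrolidin-1-yl]carbonyl}-6-methylphenyl]ethane; 14 iodomethane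
Product: 16 1,2-bis[(6R)-5-(4-{[tert-butyl(dimethyl)silyl]oxy}-2-methylbutan-2-yl)-6-{[(2R)-2-(methoxymethyl)pyrrolidin-1-yl]carbonyl}-2,6-dimethylcyclohexa-1,4-dien-1-yl]ethane, via bis(lithium enolate) 15 (not isolated)
Conditions: Li (5 equiv), NH3(l)–THF, t-BuOH (2 equiv), −78 °C; piperylene; then MeI (excess), −78 °C to −33 °C; NH4Cl
Reagents that add atoms: iodomethane (14), CI
Why: Each benzamide ring takes up two electrons from lithium and one proton from t-BuOH at C7, para to the carboxamide, which leaves a C10 lithium amide enolate (15) that survives in ammonia and is methylated at C10 by iodomethane to give the cyclohexa-1,4-diene with C8=C9 and C5=C6 in place. The closest known reaction is the Birch reduction–alkylation of benzamides of 2-(methoxymethyl)pyrrolidine to quaternary cyclohexa-2,5-diene carboxamides, used here twice in one molecule and on a 2,6-dialkyl pattern at the edge of its documented scope. No ring is closed: the step forms two C10–CH3 bonds and two stereocentres. Each C10 centre is set by the auxiliary on its own ring: lithium bridges the enolate oxygen and the methoxymethyl oxygen, the amide nitrogen turns to the C9 side away from the tertiary C4 group, and the pyrrolidine then screens one enolate face so that iodomethane enters from the other, which with the (R)-amine is expected to give the (6R) centres drawn. The step needs regioselectivity (proton at C7, methyl at C10), which the carboxamide secures by carrying the charge at C10 while the C5, C8 and C9 alkyl groups stay on alkene carbons, and face selectivity, which rests on the chelate. Because the two rings react independently, a wrong-face event on one ring gives a separable diastereomer and not the enantiomer, so the C2-symmetric product should be stereochemically enriched.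

Step 9
Reactants: 16 1,2-bis[(6R)-5-(4-{[tert-butyl(dimethyl)silyl]oxy}-2-methylbutan-2-yl)-6-{[(2R)-2-(methoxymethyl)pyrrolidin-1-yl]carbonyl}-2,6-dimethylcyclohexa-1,4-dien-1-yl]ethane
Product: 17 1,2-bis[(6R)-5-(4-hydroxy-2-methylbutan-2-yl)-6-{[(2R)-2-(methoxymethyl)pyrrolidin-1-yl]carbonyl}-2,6-dimethylcyclohexa-1,4-dien-1-yl]ethane
Conditions: TBAF, THF, rt
Reagents that add atoms: none
Why: Fluoride-induced cleavage of both silyl ethers (Si–F bond formation) leaves the dienes and the hindered amides untouched.

Step 10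
Reactants: 17 1,2-bis[(6R)-5-(4-hydroxy-2-methylbutan-2-yl)-6-{[(2R)-2-(methoxymethyl)pyrrolidin-1-yl]carbonyl}-2,6-dimethylcyclohexa-1,4-dien-1-yl]ethane
Product: 18 1,2-bis[(6R)-5-(4-iodo-2-methylbutan-2-yl)-6-{[(2R)-2-(methoxymethyl)pyrrolidin-1-yl]carbonyl}-2,6-dimethylcyclohexa-1,4-dien-1-yl]ethane
Conditions: PPh3, imidazole, I2 (premixed), CH2Cl2, 0 °C to rt
Reagents that add atoms: iodine, II
Why: Appel-type iodination of the two primary alcohols by the PPh3/I2/imidazole adduct (SN2 at C2), with iodine complexed to the phosphine beforehand so that no free iodine meets the electron-rich dienes.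

Step 11
Reactants: 18 1,2-bis[(6R)-5-(4-iodo-2-methylbutan-2-yl)-6-{[(2R)-2-(methoxymethyl)pyrrolidin-1-yl]carbonyl}-2,6-dimethylcyclohexa-1,4-dien-1-yl]ethane
Product: 21 8,8'-(ethane-1,2-diyl)bis[(8aR)-4,4,7,8a-tetramethyl-3,4,6,8a-tetrahydronaphthalen-1(2H)-one], via bis(alkyllithium) 19 (not isolated), via bis(lithium hemiaminal alkoxide) 20 (not isolated)
Conditions: t-BuLi (4.4 equiv), Et2O–pentane, −78 °C to 0 °C; then H2O
Reagents that add atoms: none
Why: Lithium–iodine exchange with t-BuLi outruns any attack on the amide and gives primary C2 alkyllithiums that add to the neighbouring C10 carboxamides in a 6-exo-trig intramolecular acylation closing both rings A; the chelated tetrahedral lithium alkoxides 20 resist a second addition and collapse to the C1 ketones on aqueous work-up with release of the auxiliary, and the quaternary C10 centres cannot epimerise.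

Step 12
Reactants: 21 8,8'-(ethane-1,2-diyl)bis[(8aR)-4,4,7,8a-tetramethyl-3,4,6,8a-tetrahydronaphthalen-1(2H)-one]
Product: 22 8,8'-(ethane-1,2-diyl)bis[(4aS,8aS)-4,4,7,8a-tetramethyl-3,4,4a,5,6,8a-hexahydronaphthalen-1(2H)-one]
Conditions: H2 (4 atm), PtO2, EtOAc, rt
Reagents that add atoms: none
Why: Heterogeneous catalytic hydrogenation reduces the trisubstituted C5=C6 bonds while the tetrasubstituted C8=C9 bonds stay inert, and hydrogen is delivered syn to the α face, opposite the axial C10 methyl and the 4β methyl as in 4,4-dimethyl-Δ5 decalin systems, which sets C5–H trans to C10–CH3 (5S, trans ring fusion).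

Step 13
Reactants: 22 8,8'-(ethane-1,2-diyl)bis[(4aS,8aS)-4,4,7,8a-tetramethyl-3,4,4a,5,6,8a-hexahydronaphthalen-1(2H)-one]
Product: 24 1,2-bis[(4aS,8aS)-2,5,5,8a-tetramethyl-3,4,4a,5,6,7,8,8a-octahydronaphthalen-1-yl]ethane (CNP0372467.1), via bis-hydrazone 23 (not isolated)
Conditions: N2H4·H2O, KOH, diethylene glycol, 130 °C then 200 °C
Reagents that add atoms: none
Why: Wolff–Kishner reduction in the Huang-Minlon mode: the C1 ketones, each with one quaternary α-carbon, form hydrazones that lose N2 under hot alkoxide to give CH2, while the tetrasubstituted C8=C9 alkenes and the non-epimerisable C5 and C10 centres are unaffected.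

**Compound list**

1 | 2,3-dimethylbenzoic acid | Cc1cccc(C(=O)O)c1C | starting material
2 | 6-iodo-2,3-dimethylbenzoic acid | Cc1ccc(I)c(C(=O)O)c1C | intermediate
3 | (R)-2-(methoxymethyl)pyrrolidine | COC[C@H]1CCCN1 | starting material
4 | 6-iodo-2,3-dimethylbenzoyl chloride (not isolated) | Cc1ccc(I)c(C(=O)Cl)c1C | intermediate
5 | (6-iodo-2,3-dimethylphenyl)[(2R)-2-(methoxymethyl)pyrrolidin-1-yl]methanone | Cc1ccc(I)c(C(=O)N2CCC[C@@H]2COC)c1C | intermediate
6 | diethyl isopropylidenemalonate (diethyl 2-(propan-2-ylidene)propanedioate) | CCOC(=O)C(=C(C)C)C(=O)OCC | starting material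
7 | arylmagnesium chloride of 5, magnesium on the former C–I carbon (C5) (not isolated) | Cc1ccc([Mg]Cl)c(C(=O)N2CCC[C@@H]2COC)c1C | intermediate
8 | diethyl 2-[2-(2-{[(2R)-2-(methoxymethyl)pyrrolidin-1-yl]carbonyl}-3,4-dimethylphenyl)propan-2-yl]propanedioate | Cc1ccc(C(C)(C)C(C(=O)OCC)C(=O)OCC)c(C(=O)N2CCC[C@@H]2COC)c1C | intermediate
9 | ethyl 3-(2-{[(2R)-2-(methoxymethyl)pyrrolidin-1-yl]carbonyl}-3,4-dimethylphenyl)-3-methylbutanoate | Cc1ccc(C(C)(C)CC(=O)OCC)c(C(=O)N2CCC[C@@H]2COC)c1C | intermediate
10 | [6-(4-hydroxy-2-methylbutan-2-yl)-2,3-dimethylphenyl][(2R)-2-(methoxymethyl)pyrrolidin-1-yl]methanone | Cc1ccc(C(C)(C)CCO)c(C(=O)N2CCC[C@@H]2COC)c1C | intermediate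
11 | [6-(4-{[tert-butyl(dimethyl)silyl]oxy}-2-methylbutan-2-yl)-2,3-dimethylphenyl][(2R)-2-(methoxymethyl)pyrrolidin-1-yl]methanone | Cc1ccc(C(C)(C)CCO[Si](C)(C)C(C)(C)C)c(C(=O)N2CCC[C@@H]2COC)c1C | intermediate
12 | benzyllithium of 11, lithium on the C11 methylene ortho to the amide (not isolated) | [Li]Cc1c(C)ccc(C(C)(C)CCO[Si](C)(C)C(C)(C)C)c1C(=O)N1CCC[C@@H]1COC | intermediate
13 | 1,2-bis[3-(4-{[tert-butyl(dimethyl)silyl]oxy}-2-methylbutan-2-yl)-2-{[(2R)-2-(methoxymethyl)pyrrolidin-1-yl]carbonyl}-6-methylphenyl]ethane (key-step precursor) | C(Cc1c(C)ccc(C(C)(C)CCO[Si](C)(C)C(C)(C)C)c1C(=O)N1CCC[C@@H]1COC)c1c(C)ccc(C(C)(C)CCO[Si](C)(C)C(C)(C)C)c1C(=O)N1CCC[C@@H]1COC | intermediate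
14 | iodomethane | CI | starting material
15 | bis(lithium amide enolate) of the doubly reduced 13, C10=C(OLi)N in each ring, C7 as CH2 (not isolated) | C(CC1=C(C)CC=C(C(C)(C)CCO[Si](C)(C)C(C)(C)C)C1=C(O[Li])N1CCC[C@@H]1COC)C1=C(C)CC=C(C(C)(C)CCO[Si](C)(C)C(C)(C)C)C1=C(O[Li])N1CCC[C@@H]1COC | intermediate
16 | 1,2-bis[(6R)-5-(4-{[tert-butyl(dimethyl)silyl]oxy}-2-methylbutan-2-yl)-6-{[(2R)-2-(methoxymethyl)pyrrolidin-1-yl]carbonyl}-2,6-dimethylcyclohexa-1,4-dien-1-yl]ethane (key-step product; ring C6 = C10) | C(CC1=C(C)CC=C(C(C)(C)CCO[Si](C)(C)C(C)(C)C)[C@]1(C)C(=O)N1CCC[C@@H]1COC)C1=C(C)CC=C(C(C)(C)CCO[Si](C)(C)C(C)(C)C)[C@]1(C)C(=O)N1CCC[C@@H]1COC | intermediate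
17 | 1,2-bis[(6R)-5-(4-hydroxy-2-methylbutan-2-yl)-6-{[(2R)-2-(methoxymethyl)pyrrolidin-1-yl]carbonyl}-2,6-dimethylcyclohexa-1,4-dien-1-yl]ethane | C(CC1=C(C)CC=C(C(C)(C)CCO)[C@]1(C)C(=O)N1CCC[C@@H]1COC)C1=C(C)CC=C(C(C)(C)CCO)[C@]1(C)C(=O)N1CCC[C@@H]1COC | intermediate
18 | 1,2-bis[(6R)-5-(4-iodo-2-methylbutan-2-yl)-6-{[(2R)-2-(methoxymethyl)pyrrolidin-1-yl]carbonyl}-2,6-dimethylcyclohexa-1,4-dien-1-yl]ethane | C(CC1=C(C)CC=C(C(C)(C)CCI)[C@]1(C)C(=O)N1CCC[C@@H]1COC)C1=C(C)CC=C(C(C)(C)CCI)[C@]1(C)C(=O)N1CCC[C@@H]1COC | intermediate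
19 | bis(primary alkyllithium) from 18, lithium on each C2 (not isolated) | C(CC1=C(C)CC=C(C(C)(C)CC[Li])[C@]1(C)C(=O)N1CCC[C@@H]1COC)C1=C(C)CC=C(C(C)(C)CC[Li])[C@]1(C)C(=O)N1CCC[C@@H]1COC | intermediate
20 | bis(lithium hemiaminal alkoxide) with both rings A closed, C1 carrying OLi and the pyrrolidine (not isolated) | C(CC1=C(C)CC=C2C(C)(C)CCC(O[Li])(N3CCC[C@@H]3COC)[C@]12C)C1=C(C)CC=C2C(C)(C)CCC(O[Li])(N3CCC[C@@H]3COC)[C@]12C | intermediate
21 | 8,8'-(ethane-1,2-diyl)bis[(8aR)-4,4,7,8a-tetramethyl-3,4,6,8a-tetrahydronaphthalen-1(2H)-one] (C1 ketones, C5=C6 and C8=C9 in each half) | C(CC1=C(C)CC=C2C(C)(C)CCC(=O)[C@]12C)C1=C(C)CC=C2C(C)(C)CCC(=O)[C@]12C | intermediate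
22 | 8,8'-(ethane-1,2-diyl)bis[(4aS,8aS)-4,4,7,8a-tetramethyl-3,4,4a,5,6,8a-hexahydronaphthalen-1(2H)-one] (trans-fused; the 8a descriptor changes from R to S by priority only) | C(CC1=C(C)CC[C@H]2C(C)(C)CCC(=O)[C@]12C)C1=C(C)CC[C@H]2C(C)(C)CCC(=O)[C@]12C | intermediate
23 | bis-hydrazone of 22 at both C1 carbonyls (not isolated) | C(CC1=C(C)CC[C@H]2C(C)(C)CCC(=NN)[C@]12C)C1=C(C)CC[C@H]2C(C)(C)CCC(=NN)[C@]12C | intermediate
24 | 1,2-bis[(4aS,8aS)-2,5,5,8a-tetramethyl-3,4,4a,5,6,7,8,8a-octahydronaphthalen-1-yl]ethane (CNP0372467.1; 5S,10S in both halves) | CC1=C(CCC2=C(C)CC[C@H]3C(C)(C)CCC[C@]23C)[C@@]2(C)CCCC(C)(C)[C@@H]2CC1 | target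

**Step count and risks**

Total steps: 13. Longest linear sequence: 13 steps (1 to 24); the amine 3, the malonate 6 and iodomethane 14 enter as purchased materials.

Steps most likely to fail:

1. Step 8. Electron transfer to the two twisted, di-ortho-substituted benzamide rings may be incomplete or may reduce the amide carbonyl instead of the ring. The crowded C10 enolates may be protonated by ammonia before they are methylated. Face selectivity may erode because the enolate is flanked by two ortho substituents. Fallback: reduction and C–C bond formation are separated. Setting out from 13, the same lithium–ammonia reduction with t-BuOH is quenched with NH4Cl to give the bis(1,4-dihydrobenzamide) with hydrogen on each C10, compound F1. F1 is then deprotonated at the doubly allylic C10–H with LiN(i-Pr)2 in THF at −78 °C, which regenerates the chelated enolate 15 in an aprotic medium where no proton source competes. Methylation with iodomethane returns to the route at 16. The enolate geometry is dictated by the two ortho groups in either mode, so the same facial sense is expected, but it should be confirmed on a single-ring sample.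

2. Step 12. The skipped diene may undergo double-bond migration on the metal surface before reduction. Uptake at C5=C6, which sits between two quaternary carbons, may be slow. Hydrogen may be delivered from the β face and give the cis fusion. Fallback: stepwise radical hydrogen-atom-transfer reduction in place of surface hydrogenation. Setting out from 21, Mn(dpm)3 (dpm = dipivaloylmethanato), PhSiH3 and t-BuOOH in i-PrOH at rt add a hydrogen atom to C6 and then quench the tertiary C5 radical from the less hindered α direction to the thermodynamically preferred trans fusion. The C5 radical has no other β-hydrogen (C4 and C10 are quaternary), so migration is excluded, and the tetrasubstituted C8=C9 should react much more slowly. The fallback makes no new compound (F0) and returns to the route at 22.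

3. Step 7. s-BuLi may deprotonate next to nitrogen or add to the amide carbonyl instead of lithiating C11. The one-electron copper oxidation may chlorinate or over-oxidise the benzylic position and give poor mass balance. Fallback: a two-electron alkylation replaces the oxidative coupling. Setting out from 11, one portion of benzyllithium 12 is quenched with hexachloroethane to give the benzylic chloride [2-(chloromethyl)-6-(4-{[tert-butyl(dimethyl)silyl]oxy}-2-methylbutan-2-yl)-3-methylphenyl][(2R)-2-(methoxymethyl)pyrrolidin-1-yl]methanone F2. F2 is then added at −78 °C to a second, separately prepared equivalent of 12, and the SN2 displacement forms C11–C12 and returns to the route at 13.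

**Further compounds**

F1 | step 8 | 1,2-bis[5-(4-{[tert-butyl(dimethyl)silyl]oxy}-2-methylbutan-2-yl)-6-{[(2R)-2-(methoxymethyl)pyrrolidin-1-yl]carbonyl}-2-methylcyclohexa-1,4-dien-1-yl]ethane (hydrogen on each C10, configuration there not defined) | C(CC1=C(C)CC=C(C(C)(C)CCO[Si](C)(C)C(C)(C)C)C1C(=O)N1CCC[C@@H]1COC)C1=C(C)CC=C(C(C)(C)CCO[Si](C)(C)C(C)(C)C)C1C(=O)N1CCC[C@@H]1COC
F0 | step 12 | none | none
F2 | step 7 | [2-(chloromethyl)-6-(4-{[tert-butyl(dimethyl)silyl]oxy}-2-methylbutan-2-yl)-3-methylphenyl][(2R)-2-(methoxymethyl)pyrrolidin-1-yl]methanone | ClCc1c(C)ccc(C(C)(C)CCO[Si](C)(C)C(C)(C)C)c1C(=O)N1CCC[C@@H]1COC
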